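# Proposed synthesis of (5S,6S,7S,10R)-eudesm-4(15)-en-6-yl (E)-4-hydroxycinnamate (21) by radical closure of ring A onto piperitone

## Analysis of the target

Target 21 is the (E)-4-hydroxycinnamate of a 6-hydroxyeudesm-4(15)-ene. In eudesmane numbering, ring A is C1–C5 plus C10 and ring B is C5–C10 of a trans-fused decalin. C4 carries the exocyclic methylene C15, C6 the acyloxy group, C7 an isopropyl group and C10 the angular methyl C14. There are four stereocentres, (5S,6S,7S,10R): three are contiguous (C5, C6, C7) and the fourth is the quaternary C10. In the chair–chair decalin, C14 is axial, H5 is axial on the opposite face, and the C6 oxygen and C7 isopropyl are both equatorial. The C5/C6/C7 array is therefore the thermodynamically preferred one once C10 is fixed. Sensitive groups are the 1,1-disubstituted exocyclic alkene (it moves into the ring under acid), the free phenol, and the cinnamate, which is a Michael acceptor and a base-labile ester on a hindered oxygen. The difficulties are the absolute configuration of the quaternary C10, which has no functional group nearby in the target, and the opposite redox adjustments needed at C4 and C6. The strategy rests on one feature: ring B with its C6 oxygen, C7 isopropyl and C10 methyl is the p-menthane skeleton of piperitone 1, whose enone β-carbon is C10 and α-carbon is C5. Ring A can then be built by attaching a C1–C4 chain at C5 and closing C1 onto C10.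

## Retrosynthetic reasoning

**Phenol (21 ⇐ 20).** The phenol is carried as its acetate and released last. An aryl acetate is far more electrophilic than the hindered secondary cinnamate, so mild transesterification should free the phenol alone.

**C4=C15 (20 ⇐ 19).** The exocyclic alkene is cut back to the C4 ketone. It is introduced late because it isomerises easily. The forward step must be non-basic, since C5 is α to this ketone and β to the acyloxy group.

**Ester C6–O (19 ⇐ 15 + 18; 18 ⇐ 17 ⇐ 16).** The ester is formed while C4 is a ketone. There is then no second hydroxyl peri to O6, so neither regiochemistry of acylation nor 1,3-acyl migration can arise. The acid part is used as acid chloride 18, made from acetate 17 of acid 16.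

**Exchange of oxidation levels at C4 and C6 (15 ⇐ 14 ⇐ 13).** Ring closure needs C6 as a ketone and C4 as a carbinol; the target needs C6 as an equatorial alcohol and C4 as a carbonyl precursor. The ketone of 13 is reduced under thermodynamic control to diol 14. The less encumbered C4 hydroxyl is then oxidised to give 15. This avoids a protecting group on O4, which would sit peri to the oxygen to be acylated.

**C7 and C5 (13 ⇐ 12).** Both centres are α to the C6 ketone. The mixture of C7 epimers from the ring closure is converged by enolisation onto the all-equatorial trans-fused isomer 13. This is why racemic 1 suffices.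

**C1–C10, ring A (12 ⇐ 11).** This is the key disconnection. It removes the quaternary centre and the ring in one cut and leaves a 2-substituted piperitone. Forward, the primary C1 radical from iodide 11 must add to the enone β-carbon, with the C4 carbinol as the only source of absolute configuration.

**C4 stereocentre (11 ⇐ 10 ⇐ 9).** The carbinol is set by catalyst-controlled enantioselective reduction of alkenyl ketone 9. The ring carbonyl is masked as its ketal so that the side-chain ketone is the only reducible carbonyl. The iodide is installed before the reduction so that the iodohydrin is never heated.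

**C4–C5 bond (9 ⇐ 8 ⇐ 7 ⇐ 4 + 5).** The chain is joined at the enone α-carbon by adding the masked α-ketovinyl anion 6 to aldehyde 5. A direct amine-catalysed hydroxyalkylation of 1 is not available because the enone is β-substituted. Oxidation to 8 erases the uncontrolled carbinol of 7.

**Activation of C5 (4 ⇐ 3 ⇐ 1).** A bromo substituent is placed at C5 by addition–elimination through 2 and the carbonyl is ketalised. Bromination is chosen over direct α-iodination, which is sluggish on β-alkylated enones.

## Alternatives that were turned down

Alternative 1: Ring B is disconnected at C6–C7. Aldehyde A2 carries the formyl group at C5, a silyloxy group at C4 and a quaternary C10 bearing the methyl and a 4-methylpent-3-enyl chain. A Lewis acid would close it in a carbonyl-ene reaction to homoallylic alcohol A1.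
- For: the chair-like transition state places hydroxyl and isopropenyl trans-diequatorial, so C6 and C7 arise together with the target's configuration and the C6 hydroxyl arrives free. On this point it is stronger than the chosen route, which needs a reduction and an equilibration.
- Against: A2 already holds three stereocentres (C4, C5 and the quaternary C10) that must be made by separate asymmetric chemistry. Its aldehyde is α-epimerisable and β-silyloxy, so it can eliminate. Two alkenes must later be hydrogenated. The C4 silyloxy group ends up peri to the hydroxyl that has to be acylated.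
- Comparison: the hardest problem, C10, is moved into the precursor rather than solved. The chosen route takes ring B ready-made from 1 and sets C10 in the ring-forming step.

Alternative 2: Ring B is disconnected at C5–C6 and C9–C10. Keto ester dienophile A4 and silyloxydiene A5 would combine under Lewis acid catalysis in a [4+2] cycloaddition to give A3.
- For: it is the most convergent option. Two C–C bonds, the quaternary C10, C5 and C6 form at once, two-point binding of the β-keto ester invites a chiral Lewis acid, and the C4 ketone/C6 oxygen pattern is correct from the start. In convergence and redox economy it is stronger than the chosen route.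
- Against: A4 is a tetrasubstituted, β-methylated dienophile, a class that reacts poorly. The adduct is cis-fused. The C5 ester is a superfluous carbon; removing it next to a β-silyloxy group risks elimination, and C5 must then be reset to the trans fusion. C7 must be set by face-selective hydrogenation of the C7=C8 alkene.
- Comparison: the chosen route builds no carbon that must be removed and leaves C5 and C7 to thermodynamic control.

Alternative 3: Ring B is disconnected at C8–C9 and C5–C6. Under base, the nitronate of nitro ketone A7 would add to enal A8, and the C4 ketone enolate would then close onto the aldehyde to give A6.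
- For: it is very short. A6 already has the hydroxyl at C6 and the ketone at C4, the pattern of 15, with all substituents equatorial. In step count it is stronger than the chosen route.
- Against: the α-branched enal A8 is a reluctant Michael acceptor and polymerises. The ketone can enolise toward C3 as well as C5. Every step is reversible, so retro-aldol and dehydration compete. The secondary nitro group at C9 must be removed, and reductive denitration of secondary nitroalkanes is inefficient. A7 still needs its quaternary centre made enantioselectively.
- Comparison: the chosen route offers a ring closure of predictable regiochemistry and a radical precursor (iodide) that leaves no trace.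

Key step: step 7

Remark: eudesmane numbering (C1–C15) is used for the bicyclic compounds and for the corresponding carbons of their precursors; racemic 1 is used because its isopropyl-bearing centre is equilibrated in step 8, and 5 is taken as purchasable (also available by hydrolysis of its dimethyl acetal).

## Route

Step 1
Reactants: 1 piperitone (racemic 6-isopropyl-3-methylcyclohex-2-en-1-one)
Product: 3 2-bromo-6-isopropyl-3-methylcyclohex-2-en-1-one (racemic), via 2,3-dibromo ketone 2 (not isolated)
Conditions: Br2, CH2Cl2, 0 °C; then Et3N, 0 °C to rt
Reagents that add atoms: bromine, BrBr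
Why: Electrophilic addition of bromine to the enone alkene followed by amine-induced loss of HBr through the acidic C5–H (addition–elimination α-bromination of an enone); unlike α-iodination with iodine and pyridine, this sequence tolerates the β-methyl group.

Step 2
Reactants: 3 2-bromo-6-isopropyl-3-methylcyclohex-2-en-1-one
Product: 4 6-bromo-10-isopropyl-7-methyl-1,4-dioxaspiro[4.5]dec-6-ene (racemic)
Conditions: HOCH2CH2OH, p-TsOH (cat.), benzene, reflux, Dean–Stark
Reagents that add atoms: ethylene glycol, OCCO
Why: Acid-catalysed ketalisation with azeotropic removal of water; α-bromo enones ketalise without migration of the double bond, and the ketal masks the ring carbonyl for the organolithium step and for the later reduction.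

Step 3
Reactants: 4 6-bromo-10-isopropyl-7-methyl-1,4-dioxaspiro[4.5]dec-6-ene; 5 4-chlorobutanal
Product: 7 4-chloro-1-(10-isopropyl-7-methyl-1,4-dioxaspiro[4.5]dec-6-en-6-yl)butan-1-ol (mixture of stereoisomers), via alkenyllithium 6 (not isolated)
Conditions: t-BuLi (2.1 equiv), THF, −78 °C; then 5, −78 °C; aq. NH4Cl, −78 °C
Reagents that add atoms: none
Why: Bromine–lithium exchange gives the masked α-ketovinyl anion 6, which should add to the unhindered aldehyde faster than it enolises it; the primary chloride is inert at −78 °C, and the new carbinol centre is left uncontrolled because step 4 erases it.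

Step 4
Reactants: 7 4-chloro-1-(10-isopropyl-7-methyl-1,4-dioxaspiro[4.5]dec-6-en-6-yl)butan-1-ol
Product: 8 4-chloro-1-(10-isopropyl-7-methyl-1,4-dioxaspiro[4.5]dec-6-en-6-yl)butan-1-one (racemic)
Conditions: Dess–Martin periodinane, NaHCO3, CH2Cl2, 0 °C to rt
Reagents that add atoms: none
Why: Dess–Martin oxidation of a secondary allylic alcohol; the bicarbonate buffer protects the acid-labile ketal, and the stereoisomer mixture converges on one racemic ketone.

Step 5
Reactants: 8 4-chloro-1-(10-isopropyl-7-methyl-1,4-dioxaspiro[4.5]dec-6-en-6-yl)butan-1-one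
Product: 9 4-iodo-1-(10-isopropyl-7-methyl-1,4-dioxaspiro[4.5]dec-6-en-6-yl)butan-1-one (racemic)
Conditions: NaI, acetone, reflux, dark
Reagents that add atoms: sodium iodide, [Na+].[I-]
Why: Finkelstein exchange (SN2) driven by precipitation of NaCl; it is done on the ketone so that a 4-halo alcohol able to close to a tetrahydrofuran is never heated.

Step 6
Reactants: 9 4-iodo-1-(10-isopropyl-7-methyl-1,4-dioxaspiro[4.5]dec-6-en-6-yl)butan-1-one
Product: 11 2-[(1R)-1-hydroxy-4-iodobutyl]-6-isopropyl-3-methylcyclohex-2-en-1-one (both C6 epimers of the ring), via iodo alcohol ketal 10 (not isolated)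
Conditions: (S)-2-methyl-CBS-oxazaborolidine (0.2 equiv), BH3·SMe2, THF, −20 °C; MeOH; then 0.5 M HCl, THF, 0 °C to rt
Reagents that add atoms: water, O
Why: Corey–Bakshi–Shibata reduction in which the tetrasubstituted alkenyl group is the large substituent and the iodopropyl chain the small one, so the (S)-catalyst should give the (R)-carbinol in both series of the remote isopropyl centre; the allylic ketal is then hydrolysed by the dilute acid of the work-up, the carbonyl oxygen coming from water.

Step 7
Reactants: 11 2-[(1R)-1-hydroxy-4-iodobutyl]-6-isopropyl-3-methylcyclohex-2-en-1-one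
Product: 12 (4R,5R,10R)-4-hydroxy-15-noreudesman-6-one (trans-fused, 4-hydroxyl equatorial; mixture of C7 epimers)
Conditions: (Me3Si)3SiH (1.3 equiv, slow addition), AIBN (0.2 equiv), PhMe (0.01 M), 80 °C
Reagents that add atoms: none
Why: The silyl radical abstracts iodine from 11, the primary C1 radical adds to C10 (the enone β-carbon), and the resulting C5 α-keto radical takes hydrogen from the silane, which carries the chain. The closest known reaction type is the silane- or stannane-mediated cyclisation of ω-haloalkyl radicals onto the β-carbon of 2-substituted cycloalk-2-enones, an intramolecular Giese addition. Ring A closes 6-endo-trig: attack at C10 is polarity-matched and gives a stabilised radical, whereas 5-exo attack at the fully substituted C5 would give a spiro ring and an unstabilised tertiary radical. C10 is controlled by C4: in the chair-like transition state the C4–O bond lies near the enone plane, pseudo-equatorial and hydrogen-bonded to the C6 carbonyl, so C4–H rather than C4–O faces the C14 methyl and the chain reaches C10 from the face that makes H4 and C14 cis, giving (10R) from (4R). C5 is set by hydrogen transfer to the planar α-keto radical from the face opposite the axial C14 methyl, giving the trans fusion; this centre stays correctable by enolisation in step 8. The step needs ring closure to outrun reduction of the C1 radical, 6-endo over 5-exo closure, and one face of C10; these are secured by slow addition of the silane at high dilution, by the substitution and polarisation of the enone, and by the hydrogen-bonded carbinol. C7 is not touched, so both epimers are carried. Any minor C10 diastereomer must be removed chromatographically here or at 13 or 14, because it becomes the enantiomeric series once C4 is oxidised in step 10.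

Step 8
Reactants: 12 (4R,5R,10R)-4-hydroxy-15-noreudesman-6-one (C7 epimer mixture)
Product: 13 (4R,5R,7S,10R)-4-hydroxy-15-noreudesman-6-one (4α-hydroxyl and 7β-isopropyl equatorial, trans-fused)
Conditions: K2CO3, MeOH, rt
Reagents that add atoms: none
Why: Base-mediated epimerisation through the enolates of the C6 ketone, as in the menthone series: the isopropyl group should settle equatorial and C5 should stay or return to the trans fusion, the all-equatorial isomer being the expected thermodynamic minimum. Carbonate is chosen to limit retro-aldol cleavage or dehydration of the β-hydroxy ketone.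

Step 9
Reactants: 13 (4R,5R,7S,10R)-4-hydroxy-15-noreudesman-6-one
Product: 14 (4R,5R,6S,7S,10R)-15-noreudesmane-4,6-diol (both hydroxyls equatorial, α)
Conditions: SmI2, H2O, Et3N, THF, rt
Reagents that add atoms: none
Why: Ketyl reduction by samarium diiodide activated with water and amine should give the more stable equatorial 6α-alcohol, since an axial hydroxyl would be syn-diaxial to C14 and chelation to the peri C4 oxygen favours the same geometry; hydride reagents would attack anti to C14 and give the axial alcohol. The reduction is fast and only weakly basic, so C5 and C7 should not epimerise.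

Step 10
Reactants: 14 (4R,5R,6S,7S,10R)-15-noreudesmane-4,6-diol
Product: 15 (5S,6S,7S,10R)-6-hydroxy-15-noreudesman-4-one (6α-hydroxyl equatorial, trans-fused)
Conditions: TEMPO (0.2 equiv), PhI(OAc)2 (1.2 equiv), CH2Cl2, rt
Reagents that add atoms: none
Why: Oxoammonium (TEMPO) oxidation is strongly retarded by α-branching; the C4 carbinol has one branched neighbour while the C6 carbinol is flanked by the ring fusion and the isopropyl-bearing C7 (menthol-type), so C4 should be oxidised selectively. The medium is non-basic and should leave C5 untouched.

Step 11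
Reactants: 16 (E)-4-hydroxycinnamic acid
Product: 17 (E)-4-acetoxycinnamic acid
Conditions: Ac2O, pyridine, rt; then H2O
Reagents that add atoms: acetic anhydride, CC(=O)OC(C)=O
Why: Pyridine-promoted O-acetylation of the phenol; the aqueous finish hydrolyses any mixed anhydride of the carboxylic acid.

Step 12
Reactants: 15 (5S,6S,7S,10R)-6-hydroxy-15-noreudesman-4-one; 17 (E)-4-acetoxycinnamic acid
Product: 19 (5S,6S,7S,10R)-4-oxo-15-noreudesman-6-yl (E)-3-(4-acetoxyphenyl)prop-2-enoate, via acid chloride 18 (not isolated)
Conditions: 17, (COCl)2, DMF (cat.), CH2Cl2, 0 °C to rt, evaporate; then 15, Et3N, DMAP, CH2Cl2, rt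
Reagents that add atoms: none
Why: Acid chloride formation and DMAP-catalysed acylation of a hindered secondary alcohol; with C4 already a ketone there is no second hydroxyl, so regiochemistry and acyl migration are not an issue, and the equatorial C6–O bond is poorly aligned for β-elimination.

Step 13
Reactants: 19 (5S,6S,7S,10R)-4-oxo-15-noreudesman-6-yl (E)-3-(4-acetoxyphenyl)prop-2-enoate
Product: 20 (5S,6S,7S,10R)-eudesm-4(15)-en-6-yl (E)-3-(4-acetoxyphenyl)prop-2-enoate
Conditions: Zn, CH2Br2, TiCl4, THF/CH2Cl2, 0 °C to rt
Reagents that add atoms: dibromomethane, BrCBr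
Why: Takai–Lombardo methylenation: the zinc–titanium methylene reagent converts ketones and leaves esters alone, and it is non-basic, so the epimerisable C5 and the β-acyloxy ketone should survive.

Step 14
Reactants: 20 (5S,6S,7S,10R)-eudesm-4(15)-en-6-yl (E)-3-(4-acetoxyphenyl)prop-2-enoate
Product: 21 (5S,6S,7S,10R)-eudesm-4(15)-en-6-yl (E)-3-(4-hydroxyphenyl)prop-2-enoate
Conditions: K2CO3 (0.3 equiv), MeOH, 0 °C; aq. NH4Cl
Reagents that add atoms: none
Why: Transesterification of the aryl acetate, which is far more electrophilic than the hindered secondary cinnamate; brief exposure at 0 °C should leave the ester, the exocyclic alkene and all stereocentres unchanged.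

## Compound list

1 | piperitone, racemic (6-isopropyl-3-methylcyclohex-2-en-1-one) | CC1=CC(=O)C(C(C)C)CC1 | starting material
2 | 2,3-dibromo-6-isopropyl-3-methylcyclohexan-1-one (stereoisomer mixture) | CC1(Br)CCC(C(C)C)C(=O)C1Br | intermediate
3 | 2-bromo-6-isopropyl-3-methylcyclohex-2-en-1-one (racemic) | CC1=C(Br)C(=O)C(C(C)C)CC1 | intermediate
4 | 6-bromo-10-isopropyl-7-methyl-1,4-dioxaspiro[4.5]dec-6-ene (racemic) | CC1=C(Br)C2(OCCO2)C(C(C)C)CC1 | intermediate
5 | 4-chlorobutanal | O=CCCCCl | starting material
6 | (10-isopropyl-7-methyl-1,4-dioxaspiro[4.5]dec-6-en-6-yl)lithium | [Li]C1=C(C)CCC(C(C)C)C12OCCO2 | intermediate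
7 | 4-chloro-1-(10-isopropyl-7-methyl-1,4-dioxaspiro[4.5]dec-6-en-6-yl)butan-1-ol (mixture of stereoisomers) | CC1=C(C(O)CCCCl)C2(OCCO2)C(C(C)C)CC1 | intermediate
8 | 4-chloro-1-(10-isopropyl-7-methyl-1,4-dioxaspiro[4.5]dec-6-en-6-yl)butan-1-one (racemic) | CC1=C(C(=O)CCCCl)C2(OCCO2)C(C(C)C)CC1 | intermediate
9 | 4-iodo-1-(10-isopropyl-7-methyl-1,4-dioxaspiro[4.5]dec-6-en-6-yl)butan-1-one (racemic) | CC1=C(C(=O)CCCI)C2(OCCO2)C(C(C)C)CC1 | intermediate
10 | (1R)-4-iodo-1-(10-isopropyl-7-methyl-1,4-dioxaspiro[4.5]dec-6-en-6-yl)butan-1-ol (both epimers at the isopropyl-bearing carbon) | CC1=C([C@H](O)CCCI)C2(OCCO2)C(C(C)C)CC1 | intermediate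
11 | 2-[(1R)-1-hydroxy-4-iodobutyl]-6-isopropyl-3-methylcyclohex-2-en-1-one (both C6 epimers of the ring) | CC1=C([C@H](O)CCCI)C(=O)C(C(C)C)CC1 | intermediate
12 | (4R,5R,10R)-4-hydroxy-15-noreudesman-6-one (trans-fused, 4α-hydroxyl equatorial, C7 epimer mixture) | O[C@@H]1CCC[C@]2(C)CCC(C(C)C)C(=O)[C@@H]12 | intermediate
13 | (4R,5R,7S,10R)-4-hydroxy-15-noreudesman-6-one (4α-hydroxyl, 7β-isopropyl, trans-fused) | O[C@@H]1CCC[C@]2(C)CC[C@@H](C(C)C)C(=O)[C@@H]12 | intermediate
14 | (4R,5R,6S,7S,10R)-15-noreudesmane-4,6-diol (4α,6α-diol) | O[C@@H]1CCC[C@]2(C)CC[C@@H](C(C)C)[C@H](O)[C@@H]12 | intermediate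
15 | (5S,6S,7S,10R)-6-hydroxy-15-noreudesman-4-one (6α-hydroxyl) | O=C1CCC[C@]2(C)CC[C@@H](C(C)C)[C@H](O)[C@@H]12 | intermediate
16 | (E)-4-hydroxycinnamic acid | O=C(O)/C=C/c1ccc(O)cc1 | starting material
17 | (E)-4-acetoxycinnamic acid | CC(=O)Oc1ccc(/C=C/C(=O)O)cc1 | intermediate
18 | (E)-4-acetoxycinnamoyl chloride | CC(=O)Oc1ccc(/C=C/C(=O)Cl)cc1 | intermediate
19 | (5S,6S,7S,10R)-4-oxo-15-noreudesman-6-yl (E)-3-(4-acetoxyphenyl)prop-2-enoate | O=C1CCC[C@]2(C)CC[C@@H](C(C)C)[C@H](OC(=O)/C=C/c3ccc(OC(C)=O)cc3)[C@@H]12 | intermediate
20 | (5S,6S,7S,10R)-eudesm-4(15)-en-6-yl (E)-3-(4-acetoxyphenyl)prop-2-enoate | C=C1CCC[C@]2(C)CC[C@@H](C(C)C)[C@H](OC(=O)/C=C/c3ccc(OC(C)=O)cc3)[C@@H]12 | intermediate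
21 | (5S,6S,7S,10R)-eudesm-4(15)-en-6-yl (E)-3-(4-hydroxyphenyl)prop-2-enoate | C=C1CCC[C@]2(C)CC[C@@H](C(C)C)[C@H](OC(=O)/C=C/c3ccc(O)cc3)[C@@H]12 | target

## Step count and least certain steps

Total step count: 14. Longest linear sequence: 13 steps (steps 1–10 and 12–14 from 1); step 11 is a one-step branch.

**Step 7 (key step).** Three things may go wrong.
- Hydrogen transfer to the C1 radical may occur before ring closure, because attack on a fully substituted β-carbon is slow.
- The iodohydrin may close ionically to a tetrahydrofuran at 80 °C.
- Face selection at C10 may be incomplete, which would lower the enantiomeric purity once C4 is oxidised.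

Fallback: the order of the two ring-A bonds is reversed and C10 is set by a catalyst. The Grignard reagent [3-(1,3-dioxolan-2-yl)propyl]magnesium chloride F1 is made from purchased 2-(3-chloropropyl)-1,3-dioxolane and magnesium. It is added to 1 under copper catalysis (CuBr·SMe2 with a chiral N-heterocyclic carbene ligand, Et2O, low temperature). This enantioselective conjugate addition should give (3R)-3-[3-(1,3-dioxolan-2-yl)propyl]-3-methyl-6-(propan-2-yl)cyclohexan-1-one F2. Aqueous acid unmasks 4-[(1R)-1-methyl-3-oxo-4-(propan-2-yl)cyclohexyl]butanal F3. K2CO3 in MeOH then closes C4–C5 by a reversible intramolecular aldol addition and equilibrates C5 and C7. The fallback sets out from 1 and should return to the route at 13.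

**Step 10.** The two equatorial carbinols may not be discriminated well enough, since both carbinol hydrogens are axial and syn to C14, and the dione may form. Fallback: O4 is protected before the reduction, starting from 13.
- TESCl and imidazole in DMF give (4R,5R,7S,10R)-4-(triethylsilyloxy)-15-noreudesman-6-one F4.
- SmI2, H2O and Et3N give (4R,5S,6S,7S,10R)-4-(triethylsilyloxy)-15-noreudesman-6-ol F5.
- Acylation with 18, Et3N and DMAP gives (4R,5S,6S,7S,10R)-4-(triethylsilyloxy)-15-noreudesman-6-yl (E)-3-(4-acetoxyphenyl)prop-2-enoate F6.
- HF·pyridine in THF releases (4R,5R,6S,7S,10R)-4-hydroxy-15-noreudesman-6-yl (E)-3-(4-acetoxyphenyl)prop-2-enoate F7.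
- F7 is oxidised at once with Dess–Martin periodinane, before the acyl group can migrate to O4.

The fallback returns to the route at 19.

**Step 8.** Enolisation toward C5 may let the cis-fused epimer build up, and the free β-hydroxy ketone may undergo retro-aldol cleavage or dehydration. Fallback: the hydroxyl is masked before equilibration. Compound 12 is silylated (TESCl, imidazole, DMF) to (4R,5R,10R)-4-(triethylsilyloxy)-15-noreudesman-6-one F8, a C7 epimer mixture. F8 is equilibrated with NaOMe in MeOH to (4R,5R,7S,10R)-4-(triethylsilyloxy)-15-noreudesman-6-one F4. HF·pyridine then removes the silyl group. The fallback sets out from 12 and returns at 13; alternatively F4 is carried on as in the fallback for step 10.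

**Step 6.** Enantioface discrimination may be incomplete for this strongly twisted, doubly flanked alkenyl ketone, and the allylic carbinol may partly ionise during the acid hydrolysis. Fallback: C4 is set in the C–C bond formation.
- Alkenyllithium 6 (from 4) is transmetallated with ZnBr2 to (10-isopropyl-7-methyl-1,4-dioxaspiro[4.5]dec-6-en-6-yl)zinc bromide F9.
- F9 is added to 5 in the presence of the enantiomer of the amino alcohol ligand MIB that delivers the (R)-carbinol, giving (1R)-4-chloro-1-(10-isopropyl-7-methyl-1,4-dioxaspiro[4.5]dec-6-en-6-yl)butan-1-ol F10.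
- Aqueous oxalic acid gives 2-[(1R)-4-chloro-1-hydroxybutyl]-6-isopropyl-3-methylcyclohex-2-en-1-one F11.
- NaI in acetone at the lowest workable temperature gives the iodide.

The fallback sets out from 4 and returns at 11.

**Step 13.** The Lewis acidic reagent may cause loss of the C6 carboxylate by β-elimination or epimerisation at C5, and the hindered ketone may convert incompletely. Fallback: methylenation and acylation are exchanged. Compound 15 is methylenated (Zn, CH2Br2, TiCl4) to (5S,6S,7S,10R)-eudesm-4(15)-en-6-ol F12. F12 is then acylated with 18, Et3N and DMAP. The fallback sets out from 15 and returns at 20.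

## Further compounds

F1 | step 7 | [3-(1,3-dioxolan-2-yl)propyl]magnesium chloride | Cl[Mg]CCCC1OCCO1
F2 | step 7 | (3R)-3-[3-(1,3-dioxolan-2-yl)propyl]-3-methyl-6-(propan-2-yl)cyclohexan-1-one (both C6 epimers) | C[C@@]1(CCCC2OCCO2)CCC(C(C)C)C(=O)C1
F3 | step 7 | 4-[(1R)-1-methyl-3-oxo-4-(propan-2-yl)cyclohexyl]butanal (both C4 epimers of the ring) | C[C@@]1(CCCC=O)CCC(C(C)C)C(=O)C1
F4 | step 10 | (4R,5R,7S,10R)-4-(triethylsilyloxy)-15-noreudesman-6-one | CC[Si](CC)(CC)O[C@@H]1CCC[C@]2(C)CC[C@@H](C(C)C)C(=O)[C@@H]12
F5 | step 10 | (4R,5S,6S,7S,10R)-4-(triethylsilyloxy)-15-noreudesman-6-ol | CC[Si](CC)(CC)O[C@@H]1CCC[C@]2(C)CC[C@@H](C(C)C)[C@H](O)[C@@H]12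
F6 | step 10 | (4R,5S,6S,7S,10R)-4-(triethylsilyloxy)-15-noreudesman-6-yl (E)-3-(4-acetoxyphenyl)prop-2-enoate | CC[Si](CC)(CC)O[C@@H]1CCC[C@]2(C)CC[C@@H](C(C)C)[C@H](OC(=O)/C=C/c3ccc(OC(C)=O)cc3)[C@@H]12
F7 | step 10 | (4R,5R,6S,7S,10R)-4-hydroxy-15-noreudesman-6-yl (E)-3-(4-acetoxyphenyl)prop-2-enoate | O[C@@H]1CCC[C@]2(C)CC[C@@H](C(C)C)[C@H](OC(=O)/C=C/c3ccc(OC(C)=O)cc3)[C@@H]12
F8 | step 8 | (4R,5R,10R)-4-(triethylsilyloxy)-15-noreudesman-6-one (C7 epimer mixture) | CC[Si](CC)(CC)O[C@@H]1CCC[C@]2(C)CCC(C(C)C)C(=O)[C@@H]12
F9 | step 6 | (10-isopropyl-7-methyl-1,4-dioxaspiro[4.5]dec-6-en-6-yl)zinc bromide | Br[Zn]C1=C(C)CCC(C(C)C)C12OCCO2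
F10 | step 6 | (1R)-4-chloro-1-(10-isopropyl-7-methyl-1,4-dioxaspiro[4.5]dec-6-en-6-yl)butan-1-ol | CC1=C([C@H](O)CCCCl)C2(OCCO2)C(C(C)C)CC1
F11 | step 6 | 2-[(1R)-4-chloro-1-hydroxybutyl]-6-isopropyl-3-methylcyclohex-2-en-1-one | CC1=C([C@H](O)CCCCl)C(=O)C(C(C)C)CC1
F12 | step 13 | (5S,6S,7S,10R)-eudesm-4(15)-en-6-ol | C=C1CCC[C@]2(C)CC[C@@H](C(C)C)[C@H](O)[C@@H]12
A1 | alternative 1 | 4-(tert-butyldimethylsilyloxy)-15-noreudesma-1,11-dien-6-ol (trans-fused, 6-hydroxyl and 7-isopropenyl equatorial) | CC(C)(C)[Si](C)(C)O[C@@H]1CC=C[C@]2(C)CC[C@@H](C(C)=C)[C@H](O)[C@@H]12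
A2 | alternative 1 | 6-(tert-butyldimethylsilyloxy)-2-methyl-2-(4-methylpent-3-en-1-yl)cyclohex-3-ene-1-carbaldehyde (configuration as in A1) | CC(C)(C)[Si](C)(C)O[C@@H]1CC=C[C@](C)(CCC=C(C)C)[C@H]1C=O
A3 | alternative 2 | methyl 6-(tert-butyldimethylsilyloxy)-4-oxo-15-noreudesm-7-ene-5-carboxylate (cis-fused, silyloxy trans to the C10 methyl) | O=C1CCC[C@]2(C)CC=C(C(C)C)[C@H](O[Si](C)(C)C(C)(C)C)[C@]12C(=O)OC
A4 | alternative 2 | methyl 2-methyl-6-oxocyclohex-1-ene-1-carboxylate | COC(=O)C1=C(C)CCCC1=O
A5 | alternative 2 | tert-butyldimethyl{[(1E)-2-(propan-2-yl)buta-1,3-dien-1-yl]oxy}silane | C=C/C(=C/O[Si](C)(C)C(C)(C)C)C(C)C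
A6 | alternative 3 | 6-hydroxy-9-nitro-15-noreudesman-4-one (trans-fused, hydroxyl, isopropyl and nitro equatorial) | O=C1CCC[C@]2(C)[C@@H]([N+](=O)[O-])C[C@@H](C(C)C)[C@H](O)[C@@H]12
A7 | alternative 3 | (S)-3-methyl-3-(nitromethyl)cyclohexan-1-one | O=C1CCC[C@](C)(C[N+](=O)[O-])C1
A8 | alternative 3 | 3-methyl-2-methylidenebutanal | C=C(C=O)C(C)C
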